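Everything rests on cutting C5–C10 and C8–C9 together. The feature exploited is ring B (carbons C5 to C10): with a transient oxygen on C6 it is a Diels–Alder cyclohexene, and the two cuts also open ring A along its four-carbon chain C1–C4, which carries the C2 oxygen between the methyl-bearing C4 and C10. In the forward sense one operation, the intramolecular Diels–Alder reaction of a (Z)-2-silyloxydiene (C5–C8) with an E-β-methyl enoate (C9=C10, ester carbon C11), closes both rings and sets C5, C8, C9 and C10 from the single stereocentre C2. The precursor is an acyclic silyloxytriene ester with defined alkene geometries.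

Key step: step 10

Assumption: the sense of induction in step 2 is taken from the preference of this catalyst class with aromatic aldehydes ((R)-catalyst, Re face), so (S)-TRIP is specified; locants C1–C20 in the text are labdane numbers.

Step 1
Reactants: 1 methyl 3,3-dimethylpent-4-enoate
Product: 2 3,3-dimethylpent-4-enal
Conditions: i-Bu2AlH (1.05 equiv), toluene, −78 °C; aq. KNaC4H4O6 (tartrate)
Reagents that add atoms: none
Why: Partial reduction of a methyl ester with i-Bu2AlH at −78 °C should stop at the aldehyde oxidation level, and the quaternary β-carbon protects the product from aldol self-condensation; no stereocentre is formed.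

Step 2
Reactants: 2 3,3-dimethylpent-4-enal; 3 allenylboronic acid pinacol ester
Product: 5 (S)-6,6-dimethyloct-7-en-1-yn-4-ol, via homopropargyl pinacol borate 4 (not isolated)
Conditions: (S)-TRIP [(S)-3,3′-bis(2,4,6-triisopropylphenyl)-1,1′-binaphthyl-2,2′-diyl hydrogen phosphate] (10 mol%), 4 Å MS, toluene, −20 °C; then aq. NaHCO3
Reagents that add atoms: none
Why: Chiral-phosphoric-acid-catalysed allenylboration (asymmetric propargylation) passes through a closed six-membered SE2′ transition state held by the catalyst, which should deliver the propargyl group to the Si face of the aldehyde and so set C2 (S here), the only stereocentre the key step needs.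

Step 3
Reactants: 5 (S)-6,6-dimethyloct-7-en-1-yn-4-ol
Product: 6 (S)-tert-butyl[(6,6-dimethyloct-7-en-1-yn-4-yl)oxy]dimethylsilane
Conditions: TBSCl, imidazole, DMF, rt
Reagents that add atoms: tert-butyldimethylsilyl chloride, CC(C)(C)[Si](C)(C)Cl
Why: Imidazole-promoted silylation of the secondary alcohol gives a TBS ether that should tolerate the organoaluminium, hydride, dissolving-metal and ylide steps that follow until step 24.

Step 4
Reactants: 6 (S)-tert-butyl[(6,6-dimethyloct-7-en-1-yn-4-yl)oxy]dimethylsilane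
Product: 8 methyl (2E,5S)-5-[(tert-butyldimethylsilyl)oxy]-3,7,7-trimethylnona-2,8-dienoate, via (E)-alkenyldimethylalane 7 (not isolated)
Conditions: Me3Al (3 equiv), Cp2ZrCl2 (0.3 equiv), CH2Cl2, 0 °C → rt; then ClCO2Me, 0 °C → rt
Reagents that add atoms: trimethylaluminium, C[Al](C)C; methyl chloroformate, COC(=O)Cl
Why: Negishi zirconium-catalysed carboalumination adds CH3 and Al syn across the terminal alkyne with the methyl on the internal carbon, and acylation of the alkenylalane occurs with retention, so the E-enoate (C11 cis to the C10 methyl) should form as one geometric isomer while the hindered vinyl group stays untouched.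

Step 5
Reactants: 8 methyl (2E,5S)-5-[(tert-butyldimethylsilyl)oxy]-3,7,7-trimethylnona-2,8-dienoate
Product: 10 methyl (2E,5R)-5-[(tert-butyldimethylsilyl)oxy]-9-hydroxy-3,7,7-trimethylnon-2-enoate, via B-alkyl-9-BBN adduct 9 (not isolated)
Conditions: 9-BBN, THF, 0 °C → rt; then H2O2, aq. NaOAc, 0 °C
Reagents that add atoms: hydrogen peroxide, OO
Why: Brown hydroboration–oxidation with 9-BBN adds anti-Markovnikov to the monosubstituted vinyl group and should ignore the electron-poor trisubstituted enoate and the ester (the C5 descriptor changes only through CIP priorities).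

Step 6
Reactants: 10 methyl (2E,5R)-5-[(tert-butyldimethylsilyl)oxy]-9-hydroxy-3,7,7-trimethylnon-2-enoate
Product: 11 methyl (2E,5R)-5-[(tert-butyldimethylsilyl)oxy]-3,7,7-trimethyl-9-oxonon-2-enoate
Conditions: Dess–Martin periodinane, NaHCO3, CH2Cl2, rt
Reagents that add atoms: none
Why: Dess–Martin oxidation converts the primary alcohol into the aldehyde (C6) under neutral conditions that leave the enoate and the silyl ether alone.

Step 7
Reactants: 11 methyl (2E,5R)-5-[(tert-butyldimethylsilyl)oxy]-3,7,7-trimethyl-9-oxonon-2-enoate; 12 (E)-1-bromoprop-1-ene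
Product: 14 methyl (2E,5R,10E)-5-[(tert-butyldimethylsilyl)oxy]-9-hydroxy-3,7,7-trimethyldodeca-2,10-dienoate (both C9 epimers), via (E)-prop-1-enyllithium 13 (not isolated)
Conditions: 12, t-BuLi (2 equiv), Et2O, −78 °C; then 11, THF, −78 °C; then H2O
Reagents that add atoms: none
Why: Lithium–bromine exchange keeps the E geometry and the alkenyllithium should add 1,2 to the aldehyde far faster than to the hindered conjugated ester at −78 °C; the new carbinol centre is uncontrolled and is removed in step 8.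

Step 8
Reactants: 14 methyl (2E,5R,10E)-5-[(tert-butyldimethylsilyl)oxy]-9-hydroxy-3,7,7-trimethyldodeca-2,10-dienoate
Product: 15 methyl (2E,5R,10E)-5-[(tert-butyldimethylsilyl)oxy]-3,7,7-trimethyl-9-oxododeca-2,10-dienoate
Conditions: Dess–Martin periodinane, NaHCO3, CH2Cl2, rt
Reagents that add atoms: none
Why: Dess–Martin oxidation of the allylic alcohol gives the E-propenyl ketone (C6 carbonyl) and erases the uncontrolled carbinol centre.

Step 9
Reactants: 15 methyl (2E,5R,10E)-5-[(tert-butyldimethylsilyl)oxy]-3,7,7-trimethyl-9-oxododeca-2,10-dienoate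
Product: 16 methyl (2E,5S,8Z,10E)-5-[(tert-butyldimethylsilyl)oxy]-3,7,7-trimethyl-9-[(triethylsilyl)oxy]dodeca-2,8,10-trienoate
Conditions: Et3SiOTf, Et3N, CH2Cl2, −78 → 0 °C
Reagents that add atoms: triethylsilyl trifluoromethanesulfonate, CC[Si](CC)(CC)OS(=O)(=O)C(F)(F)F
Why: Soft enolisation with a silyl triflate and an amine (enol silane formation) should take the α′-methylene C5 to give the cross-conjugated 2-silyloxydiene, and the Z geometry is expected because the quaternary C4 avoids the propenyl arm on C6 (allylic strain), which places the tether on the outside of the diene.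

Step 10
Reactants: 16 methyl (2E,5S,8Z,10E)-5-[(tert-butyldimethylsilyl)oxy]-3,7,7-trimethyl-9-[(triethylsilyl)oxy]dodeca-2,8,10-trienoate
Product: 17 methyl (1R,2R,4aR,7R,8aR)-7-[(tert-butyldimethylsilyl)oxy]-2,5,5,8a-tetramethyl-4-[(triethylsilyl)oxy]-1,2,4a,5,6,7,8,8a-octahydronaphthalene-1-carboxylate (trans-fused; labdane locants 2R,5R,8R,9R,10R)
Conditions: Me2AlCl (1.5 equiv), CH2Cl2, −78 → −20 °C; then Et3N, aq. NaHCO3
Reagents that add atoms: none
Why: Me2AlCl binds the ester carbonyl and the (Z)-2-silyloxydiene (C5=C6–C7=C8) adds across the E-enoate (C9=C10) in a concerted but asynchronous [4+2] in which the nucleophilic enol-silane carbon C5 bonds to the electrophilic β-carbon C10 ahead of C8–C9, so the regiochemistry imposed by the tether is also the electronically matched one. The closest known reaction is the type 1 intramolecular Diels–Alder reaction of 2-silyloxydienes with β,β-disubstituted enoates, which gives trans-decalins bearing an angular methyl group. Ring B is the cyclohexene created by the cycloaddition itself, while ring A closes through the C5–C10 bond over the four-atom tether C1–C4 in a chair (six-membered, exo with respect to C9=C10), helped by the gem-dimethyl group on C4. C5 and C10 are set by the tether chair, in which the C2 silyloxy group must be equatorial because the axial site is syn to the methyls on C4 and C10, and their trans relationship follows from the ester-endo arrangement; C9 follows from the E-alkene (C11 cis to the C10 methyl) and C8 from the E-propenyl terminus combined with endo addition. The selectivity that must be secured is the π-facial one, and the resident C2 stereocentre secures it, while the Lewis acid reinforces the endo preference. Heating in toluene is the promoter-free variant of the same step.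

Step 11
Reactants: 17 methyl (1R,2R,4aR,7R,8aR)-7-[(tert-butyldimethylsilyl)oxy]-2,5,5,8a-tetramethyl-4-[(triethylsilyl)oxy]-1,2,4a,5,6,7,8,8a-octahydronaphthalene-1-carboxylate
Product: 18 methyl (1R,4aR,7R,8aR)-7-[(tert-butyldimethylsilyl)oxy]-2,5,5,8a-tetramethyl-4-oxo-1,4,4a,5,6,7,8,8a-octahydronaphthalene-1-carboxylate
Conditions: Pd(OAc)2 (1.1 equiv), MeCN, rt
Reagents that add atoms: none
Why: Saegusa–Ito dehydrogenation of the enol silane with Pd(OAc)2 can lose a β-hydrogen only from C8, so the 7-en-6-one should form, the C8 stereocentre disappears and the neutral medium spares the acidic C9–H.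

Step 12
Reactants: 18 methyl (1R,4aR,7R,8aR)-7-[(tert-butyldimethylsilyl)oxy]-2,5,5,8a-tetramethyl-4-oxo-1,4,4a,5,6,7,8,8a-octahydronaphthalene-1-carboxylate
Product: 19 (1R,4S,4aR,7R,8aS)-7-[(tert-butyldimethylsilyl)oxy]-1-(hydroxymethyl)-2,5,5,8a-tetramethyl-1,4,4a,5,6,7,8,8a-octahydronaphthalen-4-ol (labdane locants 2R,5R,6S,9R,10S)
Conditions: i-Bu2AlH (5 equiv), CH2Cl2, −78 → 0 °C; aq. KNaC4H4O6 (tartrate)
Reagents that add atoms: none
Why: i-Bu2AlH reduces the enone in the 1,2 sense and the ester to the primary alcohol without base; hydride should enter C6 from the face opposite the axial methyls on C4 and C10 (6S alcohol), a centre that is removed again in step 14.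

Step 13
Reactants: 19 (1R,4S,4aR,7R,8aS)-7-[(tert-butyldimethylsilyl)oxy]-1-(hydroxymethyl)-2,5,5,8a-tetramethyl-1,4,4a,5,6,7,8,8a-octahydronaphthalen-4-ol
Product: 20 [(1R,4S,4aR,7R,8aS)-4-acetoxy-7-[(tert-butyldimethylsilyl)oxy]-2,5,5,8a-tetramethyl-1,4,4a,5,6,7,8,8a-octahydronaphthalen-1-yl]methyl acetate
Conditions: Ac2O, Et3N, DMAP, CH2Cl2, rt → 40 °C
Reagents that add atoms: acetic anhydride, CC(=O)OC(C)=O
Why: DMAP-catalysed acetylation converts both hydroxyls into acetates, the allylic one becoming the leaving group for step 14; mild heating is foreseen for the hindered C6 alcohol.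

Step 14
Reactants: 20 [(1R,4S,4aR,7R,8aS)-4-acetoxy-7-[(tert-butyldimethylsilyl)oxy]-2,5,5,8a-tetramethyl-1,4,4a,5,6,7,8,8a-octahydronaphthalen-1-yl]methyl acetate
Product: 21 [(1R,4aR,7R,8aR)-7-[(tert-butyldimethylsilyl)oxy]-2,5,5,8a-tetramethyl-1,4,4a,5,6,7,8,8a-octahydronaphthalen-1-yl]methanol (labdane locants 2R,5R,9R,10R)
Conditions: Li, NH3 (l), THF, −78 °C; then NH4Cl
Reagents that add atoms: none
Why: Dissolving-metal (Birch-type) reductive cleavage of the allylic C6–O bond, with protonation expected at the less substituted allyl terminus C6, should keep the trisubstituted C7=C8 alkene, while the primary acetate is cleaved to the alcohol in the same flask; no stereocentre is formed.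

Step 15
Reactants: 21 [(1R,4aR,7R,8aR)-7-[(tert-butyldimethylsilyl)oxy]-2,5,5,8a-tetramethyl-1,4,4a,5,6,7,8,8a-octahydronaphthalen-1-yl]methanol
Product: 22 (1R,4aR,7R,8aR)-7-[(tert-butyldimethylsilyl)oxy]-2,5,5,8a-tetramethyl-1,4,4a,5,6,7,8,8a-octahydronaphthalene-1-carbaldehyde
Conditions: Dess–Martin periodinane, NaHCO3, CH2Cl2, 0 °C → rt
Reagents that add atoms: none
Why: Dess–Martin oxidation under buffered, base-free conditions should give the β,γ-unsaturated aldehyde (C11) without epimerising C9 or moving the alkene into conjugation.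

Step 16
Reactants: 23 (S)-3-bromo-2-methylpropan-1-ol
Product: 24 (S)-(3-bromo-2-methylpropoxy)(tert-butyl)dimethylsilane
Conditions: TBSCl, imidazole, CH2Cl2, rt
Reagents that add atoms: tert-butyldimethylsilyl chloride, CC(C)(C)[Si](C)(C)Cl
Why: Imidazole-promoted silylation masks the hydroxyl (future C12) so that the bromide can be turned into a Grignard reagent; the stereocentre (future C13) is untouched.

Step 17
Reactants: 24 (S)-(3-bromo-2-methylpropoxy)(tert-butyl)dimethylsilane
Product: 26 (R)-4-[(tert-butyldimethylsilyl)oxy]-3-methylbutan-1-ol, via alkylmagnesium bromide 25 (not isolated)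
Conditions: Mg, THF, reflux; then (CH2O)n, 0 °C → rt; then H2O
Reagents that add atoms: formaldehyde (as paraformaldehyde), C=O
Why: Grignard formation and addition to formaldehyde lengthens the chain by the one carbon that becomes C15; the stereocentre is not involved and its descriptor changes only through CIP priorities.

Step 18
Reactants: 26 (R)-4-[(tert-butyldimethylsilyl)oxy]-3-methylbutan-1-ol
Product: 27 (R)-tert-butyl{4-[(tert-butyldiphenylsilyl)oxy]-2-methylbutoxy}dimethylsilane
Conditions: TBDPSCl, imidazole, DMF, rt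
Reagents that add atoms: tert-butyldiphenylsilyl chloride, CC(C)(C)[Si](Cl)(c1ccccc1)c1ccccc1
Why: Silylation of the new primary alcohol with the more acid-stable TBDPS group differentiates the two chain ends.

Step 19
Reactants: 27 (R)-tert-butyl{4-[(tert-butyldiphenylsilyl)oxy]-2-methylbutoxy}dimethylsilane
Product: 28 (R)-4-[(tert-butyldiphenylsilyl)oxy]-2-methylbutan-1-ol
Conditions: PPTS (cat.), EtOH, 50 °C
Reagents that add atoms: none
Why: Mild acid-catalysed alcoholysis should remove the primary TBS ether selectively, the TBDPS ether being far more stable to acid.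

Step 20
Reactants: 28 (R)-4-[(tert-butyldiphenylsilyl)oxy]-2-methylbutan-1-ol
Product: 29 (R)-tert-butyl(4-iodo-3-methylbutoxy)diphenylsilane
Conditions: I2, PPh3, imidazole, CH2Cl2, 0 °C → rt
Reagents that add atoms: iodine, II
Why: Appel-type iodination replaces the primary hydroxyl by iodide through SN2 at a CH2 group, leaving the adjacent stereocentre untouched.

Step 21
Reactants: 29 (R)-tert-butyl(4-iodo-3-methylbutoxy)diphenylsilane
Product: 30 {(2R)-4-[(tert-butyldiphenylsilyl)oxy]-2-methylbutyl}triphenylphosphonium iodide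
Conditions: PPh3, MeCN, reflux
Reagents that add atoms: triphenylphosphine, c1ccc(cc1)P(c1ccccc1)c1ccccc1
Why: SN2 quaternisation of triphenylphosphine by the primary iodide gives the Wittig salt that carries C12–C15.

Step 22
Reactants: 22 (1R,4aR,7R,8aR)-7-[(tert-butyldimethylsilyl)oxy]-2,5,5,8a-tetramethyl-1,4,4a,5,6,7,8,8a-octahydronaphthalene-1-carbaldehyde; 30 {(2R)-4-[(tert-butyldiphenylsilyl)oxy]-2-methylbutyl}triphenylphosphonium iodide
Product: 32 tert-butyl{[(3R,4Z)-5-[(1R,4aR,7R,8aR)-7-[(tert-butyldimethylsilyl)oxy]-2,5,5,8a-tetramethyl-1,4,4a,5,6,7,8,8a-octahydronaphthalen-1-yl]-3-methylpent-4-en-1-yl]oxy}diphenylsilane, via phosphonium ylide 31 (not isolated)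
Conditions: 30, KN(SiMe3)2, THF, −78 → 0 °C; then 22, −78 °C → rt
Reagents that add atoms: none
Why: Wittig olefination with a salt-free non-stabilised ylide at low temperature should form C11=C12 (mainly Z, geometry irrelevant) faster than the hindered aldehyde is enolised, so C9 and the C7=C8 position are retained, and C13 arrives with fragment 30.

Step 23
Reactants: 32 tert-butyl{[(3R,4Z)-5-[(1R,4aR,7R,8aR)-7-[(tert-butyldimethylsilyl)oxy]-2,5,5,8a-tetramethyl-1,4,4a,5,6,7,8,8a-octahydronaphthalen-1-yl]-3-methylpent-4-en-1-yl]oxy}diphenylsilane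
Product: 33 tert-butyl{[(3S)-5-[(1R,4aR,7R,8aR)-7-[(tert-butyldimethylsilyl)oxy]-2,5,5,8a-tetramethyl-1,4,4a,5,6,7,8,8a-octahydronaphthalen-1-yl]-3-methylpentyl]oxy}diphenylsilane
Conditions: TsNHNH2, NaOAc, DME/H2O, reflux
Reagents that add atoms: none
Why: Diimide generated from tosylhydrazide reduces the disubstituted C11=C12 alkene by concerted syn hydrogen transfer and should leave the much less reactive trisubstituted C7=C8 alkene (the C13 descriptor changes only through CIP priorities).

Step 24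
Reactants: 33 tert-butyl{[(3S)-5-[(1R,4aR,7R,8aR)-7-[(tert-butyldimethylsilyl)oxy]-2,5,5,8a-tetramethyl-1,4,4a,5,6,7,8,8a-octahydronaphthalen-1-yl]-3-methylpentyl]oxy}diphenylsilane
Product: 34 (3S)-5-[(1R,4aR,7R,8aR)-7-hydroxy-2,5,5,8a-tetramethyl-1,4,4a,5,6,7,8,8a-octahydronaphthalen-1-yl]-3-methylpentan-1-ol
Conditions: Bu4NF, THF, rt → 40 °C; then H2O
Reagents that add atoms: none
Why: Fluoride-induced desilylation removes the secondary TBS ether at C2 and the primary TBDPS ether at C15 in one operation.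

Step 25
Reactants: 34 (3S)-5-[(1R,4aR,7R,8aR)-7-hydroxy-2,5,5,8a-tetramethyl-1,4,4a,5,6,7,8,8a-octahydronaphthalen-1-yl]-3-methylpentan-1-ol
Product: 35 (3S)-5-[(1R,4aR,7R,8aR)-7-acetoxy-2,5,5,8a-tetramethyl-1,4,4a,5,6,7,8,8a-octahydronaphthalen-1-yl]-3-methylpentyl acetate (target; labdane locants 2R,5R,9R,10R,13S)
Conditions: Ac2O, pyridine, DMAP, CH2Cl2, rt
Reagents that add atoms: acetic anhydride, CC(=O)OC(C)=O
Why: DMAP-catalysed acetylation of the equatorial C2 alcohol and the primary C15 alcohol gives the diacetate without touching any stereocentre.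

Compound list
1 | methyl 3,3-dimethylpent-4-enoate | COC(=O)CC(C)(C)C=C | starting material
2 | 3,3-dimethylpent-4-enal | O=CCC(C)(C)C=C | intermediate
3 | allenylboronic acid pinacol ester [4,4,5,5-tetramethyl-2-(propa-1,2-dien-1-yl)-1,3,2-dioxaborolane] | C=C=CB1OC(C)(C)C(C)(C)O1 | starting material
4 | (S)-2-[(6,6-dimethyloct-7-en-1-yn-4-yl)oxy]-4,4,5,5-tetramethyl-1,3,2-dioxaborolane (not isolated) | C#CC[C@H](OB1OC(C)(C)C(C)(C)O1)CC(C)(C)C=C | intermediate
5 | (S)-6,6-dimethyloct-7-en-1-yn-4-ol | C#CC[C@H](O)CC(C)(C)C=C | intermediate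
6 | (S)-tert-butyl[(6,6-dimethyloct-7-en-1-yn-4-yl)oxy]dimethylsilane | C#CC[C@H](O[Si](C)(C)C(C)(C)C)CC(C)(C)C=C | intermediate
7 | {(1E,4R)-4-[(tert-butyldimethylsilyl)oxy]-2,6,6-trimethylocta-1,7-dien-1-yl}dimethylalumane (not isolated) | C[Al](C)/C=C(\C)C[C@H](O[Si](C)(C)C(C)(C)C)CC(C)(C)C=C | intermediate
8 | methyl (2E,5S)-5-[(tert-butyldimethylsilyl)oxy]-3,7,7-trimethylnona-2,8-dienoate | COC(=O)/C=C(\C)C[C@H](O[Si](C)(C)C(C)(C)C)CC(C)(C)C=C | intermediate
9 | methyl (2E,5R)-9-(9-borabicyclo[3.3.1]nonan-9-yl)-5-[(tert-butyldimethylsilyl)oxy]-3,7,7-trimethylnon-2-enoate (not isolated) | COC(=O)/C=C(\C)C[C@H](O[Si](C)(C)C(C)(C)C)CC(C)(C)CCB1C2CCCC1CCC2 | intermediate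
10 | methyl (2E,5R)-5-[(tert-butyldimethylsilyl)oxy]-9-hydroxy-3,7,7-trimethylnon-2-enoate | COC(=O)/C=C(\C)C[C@H](O[Si](C)(C)C(C)(C)C)CC(C)(C)CCO | intermediate
11 | methyl (2E,5R)-5-[(tert-butyldimethylsilyl)oxy]-3,7,7-trimethyl-9-oxonon-2-enoate | COC(=O)/C=C(\C)C[C@H](O[Si](C)(C)C(C)(C)C)CC(C)(C)CC=O | intermediate
12 | (E)-1-bromoprop-1-ene | C/C=C/Br | starting material
13 | (E)-prop-1-enyllithium (not isolated) | C/C=C/[Li] | intermediate
14 | methyl (2E,5R,10E)-5-[(tert-butyldimethylsilyl)oxy]-9-hydroxy-3,7,7-trimethyldodeca-2,10-dienoate (both C9 epimers) | COC(=O)/C=C(\C)C[C@H](O[Si](C)(C)C(C)(C)C)CC(C)(C)CC(O)/C=C/C | intermediate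
15 | methyl (2E,5R,10E)-5-[(tert-butyldimethylsilyl)oxy]-3,7,7-trimethyl-9-oxododeca-2,10-dienoate | COC(=O)/C=C(\C)C[C@H](O[Si](C)(C)C(C)(C)C)CC(C)(C)CC(=O)/C=C/C | intermediate
16 | methyl (2E,5S,8Z,10E)-5-[(tert-butyldimethylsilyl)oxy]-3,7,7-trimethyl-9-[(triethylsilyl)oxy]dodeca-2,8,10-trienoate | COC(=O)/C=C(\C)C[C@H](O[Si](C)(C)C(C)(C)C)CC(C)(C)/C=C(O[Si](CC)(CC)CC)/C=C/C | intermediate
17 | methyl (1R,2R,4aR,7R,8aR)-7-[(tert-butyldimethylsilyl)oxy]-2,5,5,8a-tetramethyl-4-[(triethylsilyl)oxy]-1,2,4a,5,6,7,8,8a-octahydronaphthalene-1-carboxylate | COC(=O)[C@@H]1[C@H](C)C=C(O[Si](CC)(CC)CC)[C@@H]2C(C)(C)C[C@@H](O[Si](C)(C)C(C)(C)C)C[C@@]12C | intermediate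
18 | methyl (1R,4aR,7R,8aR)-7-[(tert-butyldimethylsilyl)oxy]-2,5,5,8a-tetramethyl-4-oxo-1,4,4a,5,6,7,8,8a-octahydronaphthalene-1-carboxylate | COC(=O)[C@@H]1C(C)=CC(=O)[C@@H]2C(C)(C)C[C@@H](O[Si](C)(C)C(C)(C)C)C[C@@]12C | intermediate
19 | (1R,4S,4aR,7R,8aS)-7-[(tert-butyldimethylsilyl)oxy]-1-(hydroxymethyl)-2,5,5,8a-tetramethyl-1,4,4a,5,6,7,8,8a-octahydronaphthalen-4-ol | OC[C@@H]1C(C)=C[C@H](O)[C@@H]2C(C)(C)C[C@@H](O[Si](C)(C)C(C)(C)C)C[C@@]12C | intermediate
20 | [(1R,4S,4aR,7R,8aS)-4-acetoxy-7-[(tert-butyldimethylsilyl)oxy]-2,5,5,8a-tetramethyl-1,4,4a,5,6,7,8,8a-octahydronaphthalen-1-yl]methyl acetate | CC(=O)OC[C@@H]1C(C)=C[C@H](OC(C)=O)[C@@H]2C(C)(C)C[C@@H](O[Si](C)(C)C(C)(C)C)C[C@@]12C | intermediate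
21 | [(1R,4aR,7R,8aR)-7-[(tert-butyldimethylsilyl)oxy]-2,5,5,8a-tetramethyl-1,4,4a,5,6,7,8,8a-octahydronaphthalen-1-yl]methanol | OC[C@@H]1C(C)=CC[C@@H]2C(C)(C)C[C@@H](O[Si](C)(C)C(C)(C)C)C[C@@]12C | intermediate
22 | (1R,4aR,7R,8aR)-7-[(tert-butyldimethylsilyl)oxy]-2,5,5,8a-tetramethyl-1,4,4a,5,6,7,8,8a-octahydronaphthalene-1-carbaldehyde | O=C[C@@H]1C(C)=CC[C@@H]2C(C)(C)C[C@@H](O[Si](C)(C)C(C)(C)C)C[C@@]12C | intermediate
23 | (S)-3-bromo-2-methylpropan-1-ol | OC[C@H](C)CBr | starting material
24 | (S)-(3-bromo-2-methylpropoxy)(tert-butyl)dimethylsilane | CC(C)(C)[Si](C)(C)OC[C@H](C)CBr | intermediate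
25 | {(2S)-3-[(tert-butyldimethylsilyl)oxy]-2-methylpropyl}magnesium bromide (not isolated) | CC(C)(C)[Si](C)(C)OC[C@H](C)C[Mg]Br | intermediate
26 | (R)-4-[(tert-butyldimethylsilyl)oxy]-3-methylbutan-1-ol | CC(C)(C)[Si](C)(C)OC[C@H](C)CCO | intermediate
27 | (R)-tert-butyl{4-[(tert-butyldiphenylsilyl)oxy]-2-methylbutoxy}dimethylsilane | CC(C)(C)[Si](C)(C)OC[C@H](C)CCO[Si](c1ccccc1)(c1ccccc1)C(C)(C)C | intermediate
28 | (R)-4-[(tert-butyldiphenylsilyl)oxy]-2-methylbutan-1-ol | OC[C@H](C)CCO[Si](c1ccccc1)(c1ccccc1)C(C)(C)C | intermediate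
29 | (R)-tert-butyl(4-iodo-3-methylbutoxy)diphenylsilane | IC[C@H](C)CCO[Si](c1ccccc1)(c1ccccc1)C(C)(C)C | intermediate
30 | {(2R)-4-[(tert-butyldiphenylsilyl)oxy]-2-methylbutyl}triphenylphosphonium iodide | [I-].c1ccccc1[P+](c1ccccc1)(c1ccccc1)C[C@H](C)CCO[Si](c1ccccc1)(c1ccccc1)C(C)(C)C | intermediate
31 | {(2R)-4-[(tert-butyldiphenylsilyl)oxy]-2-methylbutylidene}triphenylphosphorane (not isolated) | c1ccccc1P(c1ccccc1)(c1ccccc1)=C[C@H](C)CCO[Si](c1ccccc1)(c1ccccc1)C(C)(C)C | intermediate
32 | tert-butyl{[(3R,4Z)-5-[(1R,4aR,7R,8aR)-7-[(tert-butyldimethylsilyl)oxy]-2,5,5,8a-tetramethyl-1,4,4a,5,6,7,8,8a-octahydronaphthalen-1-yl]-3-methylpent-4-en-1-yl]oxy}diphenylsilane | CC(C)(C)[Si](c1ccccc1)(c1ccccc1)OCC[C@@H](C)/C=C\[C@@H]1C(C)=CC[C@@H]2C(C)(C)C[C@@H](O[Si](C)(C)C(C)(C)C)C[C@@]12C | intermediate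
33 | tert-butyl{[(3S)-5-[(1R,4aR,7R,8aR)-7-[(tert-butyldimethylsilyl)oxy]-2,5,5,8a-tetramethyl-1,4,4a,5,6,7,8,8a-octahydronaphthalen-1-yl]-3-methylpentyl]oxy}diphenylsilane | CC(C)(C)[Si](c1ccccc1)(c1ccccc1)OCC[C@@H](C)CC[C@@H]1C(C)=CC[C@@H]2C(C)(C)C[C@@H](O[Si](C)(C)C(C)(C)C)C[C@@]12C | intermediate
34 | (3S)-5-[(1R,4aR,7R,8aR)-7-hydroxy-2,5,5,8a-tetramethyl-1,4,4a,5,6,7,8,8a-octahydronaphthalen-1-yl]-3-methylpentan-1-ol | OCC[C@@H](C)CC[C@@H]1C(C)=CC[C@@H]2C(C)(C)C[C@@H](O)C[C@@]12C | intermediate
35 | (3S)-5-[(1R,4aR,7R,8aR)-7-acetoxy-2,5,5,8a-tetramethyl-1,4,4a,5,6,7,8,8a-octahydronaphthalen-1-yl]-3-methylpentyl acetate, CNP0220683.1 | CC(=O)OCC[C@@H](C)CC[C@@H]1C(C)=CC[C@@H]2C(C)(C)C[C@@H](OC(C)=O)C[C@@]12C | target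

Total step count: 25. Longest linear sequence: 19 steps (steps 1–15 and 22–25); the side chain salt 30 takes 6 steps (16–21).

Steps most likely to fail

Step 10. The cycloaddition may stall at the hindered C5–C10 bond, the enol silane may be lost by protodesilylation, or endo/exo control may be poor so that cis-fused material forms. The fallback sets out from enone 15. LiN(SiMe3)2 in THF–hexane (−78 °C → rt) should deprotonate C5, and the cross-conjugated dienolate should undergo an intramolecular double Michael addition (C5 to C10 over the same chair tether, then the ester enolate carbon C9 to C8). Brief NaOMe/MeOH equilibration of the α-carbons C5 and C9 should then converge on the trans-fused saturated 6-keto ester F1 with the equatorial ester. IBX in DMSO–toluene at 70 °C can desaturate only across C7–C8, because C4 and C10 are quaternary, and comes back to the route at enone ester 18.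

Step 14. Protonation may occur at the tertiary allyl terminus C8, which would move the alkene to C6=C7, or acyl–oxygen cleavage may merely return the allylic alcohol. The fallback sets out from diacetate 20 and uses palladium-catalysed hydride transfer instead of electron transfer: Pd(PPh3)4 (5 mol%) with LiBHEt3 in THF at rt. The allylic acetate should ionise anti to a π-allylpalladium species, and hydride should be delivered to the less hindered terminus C6. The same hydride cleaves the primary acetate, so the route is rejoined directly at alcohol 21 and no new compound is made (F0).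

Step 22. The basic ylide may enolise the hindered β,γ-unsaturated aldehyde, causing epimerisation at C9 or migration of the alkene into conjugation, or the addition may be too slow. The fallback sets out from iodide 29 and aldehyde 22 and replaces olefination–reduction by addition–deoxygenation. Mg in Et2O converts 29 into the alkylmagnesium iodide F2, which is added to 22 in the presence of CeCl3 at −78 °C (weakly basic organocerium addition) to give the C11 carbinol F3 as a mixture of epimers. NaH, CS2 and MeI give the S-methyl xanthate F4, and Barton–McCombie reduction (Bu3SnH, AIBN, toluene, 90 °C) removes the C11 oxygen and comes back to the route at 33, so that step 23 is not needed.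

Further compounds
F1 | step 10 | methyl (1R,4aR,7R,8aR)-7-[(tert-butyldimethylsilyl)oxy]-2,5,5,8a-tetramethyl-4-oxodecahydronaphthalene-1-carboxylate (C2 epimers of the ring methyl) | COC(=O)[C@@H]1C(C)CC(=O)[C@@H]2C(C)(C)C[C@@H](O[Si](C)(C)C(C)(C)C)C[C@@]12C
F0 | step 14 | none | none
F2 | step 22 | {(2R)-4-[(tert-butyldiphenylsilyl)oxy]-2-methylbutyl}magnesium iodide | I[Mg]C[C@H](C)CCO[Si](c1ccccc1)(c1ccccc1)C(C)(C)C
F3 | step 22 | (3R)-5-[(tert-butyldiphenylsilyl)oxy]-1-[(1R,4aR,7R,8aR)-7-[(tert-butyldimethylsilyl)oxy]-2,5,5,8a-tetramethyl-1,4,4a,5,6,7,8,8a-octahydronaphthalen-1-yl]-3-methylpentan-1-ol (both C1 epimers) | CC(C)(C)[Si](c1ccccc1)(c1ccccc1)OCC[C@@H](C)CC(O)[C@@H]1C(C)=CC[C@@H]2C(C)(C)C[C@@H](O[Si](C)(C)C(C)(C)C)C[C@@]12C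
F4 | step 22 | O-{(3R)-5-[(tert-butyldiphenylsilyl)oxy]-1-[(1R,4aR,7R,8aR)-7-[(tert-butyldimethylsilyl)oxy]-2,5,5,8a-tetramethyl-1,4,4a,5,6,7,8,8a-octahydronaphthalen-1-yl]-3-methylpentyl} S-methyl carbonodithioate | CC(C)(C)[Si](c1ccccc1)(c1ccccc1)OCC[C@@H](C)CC(OC(=S)SC)[C@@H]1C(C)=CC[C@@H]2C(C)(C)C[C@@H](O[Si](C)(C)C(C)(C)C)C[C@@]12C
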